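## The problem

Target **29** is a trans-fused hexahydroindenone. Ring A is a cyclopentanone (C1 with ethyl, C2 the ketone, C3 with methyl, C3a, C7a). It shares the C3a–C7a bond with ring B, a cyclohexene (C3a, C4 with methyl, C5, C6 with ethyl and (E)-styryl, C7 with ethyl and the carboxyl group, C7a). With this numbering the six stereocentres are 1S,3S,3aR,6S,7R,7aR.

C1 and C3 flank the ketone and can be set last by equilibration. The real task is the contiguous set C3a, C7a, C7 and C6, in which C6 and C7 are adjacent all-carbon quaternary centres with cis ethyl groups. C3a and C7a can control C6 and C7, but not the reverse, because nothing at C6 or C7 can be corrected afterwards.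

The C7 carboxyl is flanked by a quaternary and a tertiary carbon and will resist acyl chemistry once made. It also lies close to the C4=C5 alkene, so strong acid threatens lactonisation. The styryl and ring alkenes rule out hydrogenolysis, ozonolysis and unselective hydride or borane chemistry late in the route.

Seen from the carboxyl group, C7 (α), C6 (β, fully substituted) and C4=C5 (γ,δ) form the unsaturated acid array left by an ester enolate Claisen rearrangement. Because C7 and C4 are also joined through C7a–C3a, the ester is a six-membered lactone (C7 as α-carbon, ring oxygen on C4) with a dienyl arm on C4. Its [3,3] shift would form C6–C7, both quaternary centres and ring B at once.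

## Retrosynthesis

**Ring A last (29 ⇒ 27 ⇒ 25).** The C2–C3 bond is cut by a Dieckmann condensation after placing a sacrificial methoxycarbonyl group on C3; the C3 methyl is put on the resulting β-keto ester. Ring A cannot be present earlier: a trans-fused five-membered ring cannot span the boat of the key step. Triester **25** is a trans-1,2-disubstituted cyclohexene with one CH2CO2Me arm and one CH(Et)CO2Me arm, the classical substrate for closing a trans-hydrindan-2-one. The forward reaction must enolise at C3 and acylate at C2 without touching the C7 ester. One operation (LiI) is then asked to remove the C3 ester, cleave the hindered C7 methyl ester by attack at the methyl carbon, and allow C1 and C3 to settle trans to their ring-fusion neighbours.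

**Arms at the right oxidation level (25 ⇒ 20).** No C–C bond is cut. The two arms must be inert to an amide base during the key step, so they cannot be esters there. The C7a arm is carried as a but-1-en-2-yl group (a masked CH(Et)CH2OH that is flat and small), and the C3a arm as a silyl-protected 2-hydroxyethyl group. Hydroboration and one chromic acid oxidation then give both acids.

**Key disconnection (20 ⇒ 17).** The C6–C7 bond is cut and the C4–O bond re-formed, which turns acid **20** into dienyl lactone **17**. Against stepwise alkylation at C7 or conjugate addition at C6, this cut makes both quaternary centres in one intramolecular, stereospecific event. Their relative configuration comes from the alkene geometry and a ring-enforced boat, not from reagent approach to a crowded centre. The precursor is one ring and two quaternary carbons simpler. The forward reaction needs clean enolisation at C7, the (E)-C5=C6 geometry with ethyl cis to C4, and the C7a arm cis to the dienyl arm on the lactone.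

**The diene after the lactone is built (17 ⇒ 16 ⇒ 15 ⇒ 14 ⇒ 13).** The C6–ethyl and C6–styryl bonds are cut back to a 1,1-dibromoalkene, and that to a C5 aldehyde. Sequential coupling of a 1,1-dibromoalkene fixes the geometry by mechanism: the bromide trans to C4 reacts first (styryl), the hindered cis bromide second (ethyl). The neighbouring option, adding a dienyl metal to a C4 methyl ketone, was rejected for two reasons. It needs a geometrically pure dienyl halide, and a Felkin–Anh analysis with the branched C7a carbon as the large group predicts the wrong C4 epimer. Delaying the diene also keeps the acid-labile tertiary dienylic C–O bond out of ten earlier steps.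

**C7a and C7 on the lactone template (13 ⇒ 11 ⇒ 9).** The C7a–butenyl bond is cut by conjugate addition and the C7–ethyl bond by enolate alkylation. In unsaturated lactone **9** the C3a side chain and the axial C4 methyl group lie on the same face, so a cuprate must enter anti to both. That places the arm trans to the C3a arm and cis to the future dienyl arm, as the key step requires. The C7 configuration is irrelevant because enolisation erases it.

**The lactone ring (9 ⇒ 8 ⇒ 7 ⇒ 6).** The C7=C7a bond is cut by ring-closing metathesis and the acyl–oxygen bond by acylation. This is the shortest entry to a 5,6-dihydropyran-2-one from a tertiary homoallylic alcohol. It is only possible because the diene is not yet present: a styryl diene would offer the catalyst a competing six-membered closure.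

**C3a and C4 (6 ⇒ 5 ⇒ 4).** The C3a–vinyl bond is cut by opening an epoxide at its secondary carbon, and the C4–O bond by asymmetric epoxidation. This sets the tertiary carbinol by reagent control and C3a by stereospecific inversion, avoiding acyclic induction at a ketone. The analysis of relative configuration demands the (Z)-allylic alcohol **4**: only then does the C3a side chain end cis to the C4 methyl group in the lactone.

**Starting materials (4 ⇒ 3 ⇒ 1 + 2).** The C4=C3a bond of **3** is cut by a Z-selective phosphonate olefination of aldehyde **1** with reagent **2**.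

## Roads not taken

**Alternative 1:** Hydride-interrupted Nazarov cyclisation. The cut is C3a–C7a. An E,E cross-conjugated dienone **A1** would be activated by BF3·OEt2, close by conrotation, and the oxyallyl cation would be reduced by Et3SiH to the all-trans cyclopentanone **A2**.
- Merits: ring A with its trans C3a/C7a relationship arises in one step from an acyclic precursor, with no Dieckmann, methylation or decarboxylation. In step count for ring A this road is better than the chosen plan, which spends six steps after the key step.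
- Weak points: the sense of conrotation must be relayed from a single allylic ether stereocentre on the C3a arm, which is a modest torquoselective bias. Simple alkyl dienones are reluctant Nazarov substrates. Above all, **A2** still lacks ring B and both quaternary carbons, so the hardest part of the molecule would have to be built on a base-sensitive cyclopentanone.
- Comparison: the chosen plan solves C6 and C7 first, by a mechanism that fixes their relative configuration, and accepts a longer but conventional ring A endgame.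

**Alternative 2:** Ring-closing metathesis with selection between diastereotopic vinyl groups. The cut is C4=C5. Triene **A3** carries an isopropenyl group on C3a and two vinyl groups on C6; the second-generation Grubbs catalyst would close ring B to **A4**.
- Merits: metathesis is milder and more predictable than a lactone enolate rearrangement, and ring A with its ketone is already in place. In these respects it is better than the chosen key step.
- Weak points: the closure must form a trisubstituted alkene next to a quaternary carbon. The configuration at C6 rests only on a conformational preference between two vinyl groups. **A3** already contains the C6–C7 quaternary pair in an acyclic setting, so the real difficulty moves into the precursor. The remaining vinyl group must still be converted into styryl at a neopentyl position.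
- Comparison: the chosen plan has to set a crowded boat transition state against this, but it creates the quaternary pair, not merely encloses it.

**Alternative 3:** Diels–Alder reaction of 2,3-diethylmaleic anhydride. The cuts are C5–C6 and C7–C7a. Anhydride **A5** and chiral 1-amino-3-siloxybutadiene **A6** would combine endo; acid would then release enone anhydride **A7**.
- Merits: the cis diethyl pair comes directly from the dienophile geometry, with absolute control from the amine. It is the shortest route to the two quaternary carbons, clearly shorter than the thirteen steps the chosen plan needs before its key step.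
- Weak points: tetrasubstituted maleic anhydrides are poor dienophiles. In **A7** the two anhydride carbonyls are nearly equivalent, yet one must become the C7 acid and the other a styryl group. C7a is a bare methylene, C4 lacks its methyl group and the ketone sits at C3a, so ring A with its trans fusion still has to be built by several further stereocontrolled steps.
- Comparison: the chosen plan gives a ring B product in which every carbon already has its final substituent or a direct precursor of it.

Key step: step 14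

Assumption: compounds **1** and **2** and all reagents named in the steps are purchased. The side-chain centre C1 in **22**–**25** and the centres C1 and C3 in **26**–**28** are not controlled; they are written without configuration because both end α to the C2 ketone and are set by the final equilibration.

## Route

Step 1
Reactants: 1 3-[(tert-butyldimethylsilyl)oxy]propanal; 2 ethyl 2-[bis(2,2,2-trifluoroethoxy)phosphoryl]propanoate
Product: 3 ethyl (2Z)-5-[(tert-butyldimethylsilyl)oxy]-2-methylpent-2-enoate
Conditions: KN(SiMe3)2, 18-crown-6, THF, −78 °C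
Reagents that add atoms: none
Why: Still–Gennari olefination; the electron-poor phosphonate eliminates fast from the kinetic adduct and should give the (Z)-trisubstituted enoate that the later epoxide opening needs.

Step 2
Reactants: 3 ethyl (2Z)-5-[(tert-butyldimethylsilyl)oxy]-2-methylpent-2-enoate
Product: 4 (2Z)-5-[(tert-butyldimethylsilyl)oxy]-2-methylpent-2-en-1-ol
Conditions: iBu2AlH, CH2Cl2, −78 °C; aq. KNaC4H4O6
Reagents that add atoms: none
Why: 1,2-reduction of a conjugated ester by an aluminium hydride; the alkene geometry and the silyl ether are not affected.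

Step 3
Reactants: 4 (2Z)-5-[(tert-butyldimethylsilyl)oxy]-2-methylpent-2-en-1-ol
Product: 5 [(2R,3S)-3-[2-[(tert-butyldimethylsilyl)oxy]ethyl]-2-methyloxiran-2-yl]methanol
Conditions: Ti(OiPr)4 (cat.), D-(−)-diethyl tartrate, t-BuOOH, 4 Å MS, CH2Cl2, −20 °C
Reagents that add atoms: tert-butyl hydroperoxide, CC(C)(C)OO
Why: Sharpless asymmetric epoxidation; the D-(−)-tartrate complex delivers oxygen to the face opposite to that used by the L-(+)-ligand (which gives 2S epoxides of this substitution type), setting C4 (2R) by reagent control.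

Step 4
Reactants: 5 [(2R,3S)-3-[2-[(tert-butyldimethylsilyl)oxy]ethyl]-2-methyloxiran-2-yl]methanol
Product: 6 (2S,3S)-3-[2-[(tert-butyldimethylsilyl)oxy]ethyl]-2-methylpent-4-ene-1,2-diol
Conditions: CH2=CHMgBr, CuI (cat.), THF, −30 → 0 °C
Reagents that add atoms: vinylmagnesium bromide, C=C[Mg]Br
Why: Copper-catalysed Grignard opening of a 2,3-epoxy alcohol; the fully substituted C2 blocks attack there, so the vinyl group enters at the secondary carbon with inversion and sets C3a.

Step 5
Reactants: 6 (2S,3S)-3-[2-[(tert-butyldimethylsilyl)oxy]ethyl]-2-methylpent-4-ene-1,2-diol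
Product: 7 (2S,3S)-3-[2-[(tert-butyldimethylsilyl)oxy]ethyl]-2-methyl-1-[(triethylsilyl)oxy]pent-4-en-2-ol
Conditions: Et3SiCl, imidazole, CH2Cl2, −20 °C
Reagents that add atoms: chlorotriethylsilane, CC[Si](Cl)(CC)CC
Why: Selective silylation of the primary hydroxyl; the tertiary hydroxyl is too hindered to react at low temperature.

Step 6
Reactants: 7 (2S,3S)-3-[2-[(tert-butyldimethylsilyl)oxy]ethyl]-2-methyl-1-[(triethylsilyl)oxy]pent-4-en-2-ol
Product: 8 (2S,3S)-3-[2-[(tert-butyldimethylsilyl)oxy]ethyl]-2-methyl-1-[(triethylsilyl)oxy]pent-4-en-2-yl prop-2-enoate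
Conditions: CH2=CHCOCl, iPr2NEt, DMAP (cat.), CH2Cl2, 0 °C → rt
Reagents that add atoms: acryloyl chloride, C=CC(=O)Cl
Why: DMAP-catalysed acylation of a tertiary alcohol by a reactive acid chloride; it installs C8 and C7 of the lactone.

Step 7
Reactants: 8 (2S,3S)-3-[2-[(tert-butyldimethylsilyl)oxy]ethyl]-2-methyl-1-[(triethylsilyl)oxy]pent-4-en-2-yl prop-2-enoate
Product: 9 (5S,6S)-5-[2-[(tert-butyldimethylsilyl)oxy]ethyl]-6-methyl-6-[[(triethylsilyl)oxy]methyl]-5,6-dihydro-2H-pyran-2-one
Conditions: second-generation Grubbs catalyst (H2IMes)(PCy3)Cl2Ru=CHPh (cat.), CH2Cl2, 40 °C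
Reagents that add atoms: none
Why: Ring-closing metathesis of an acrylate with a terminal vinyl group gives the six-membered unsaturated lactone; no other alkene is present at this stage.

Step 8
Reactants: 9 (5S,6S)-5-[2-[(tert-butyldimethylsilyl)oxy]ethyl]-6-methyl-6-[[(triethylsilyl)oxy]methyl]-5,6-dihydro-2H-pyran-2-one
Product: 11 (4R,5S,6S)-4-(but-1-en-2-yl)-5-[2-[(tert-butyldimethylsilyl)oxy]ethyl]-6-methyl-6-[[(triethylsilyl)oxy]methyl]oxan-2-one, via trimethylsilyl ketene acetal 10 (not isolated)
Conditions: CH2=C(Et)MgBr (from 2-bromobut-1-ene, Mg, THF), CuBr·SMe2 (cat.), Me3SiCl, THF, −78 °C; aq. NH4Cl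
Reagents that add atoms: 2-bromobut-1-ene (as its Grignard reagent), C=C(Br)CC
Why: Copper-catalysed conjugate addition to a 5,6-dihydropyran-2-one; attack at C7a should occur anti to the C3a side chain and anti to the axial C4 methyl group, placing the butenyl arm trans to the C3a arm.

Step 9
Reactants: 11 (4R,5S,6S)-4-(but-1-en-2-yl)-5-[2-[(tert-butyldimethylsilyl)oxy]ethyl]-6-methyl-6-[[(triethylsilyl)oxy]methyl]oxan-2-one
Product: 13 (3R,4S,5S,6S)-4-(but-1-en-2-yl)-5-[2-[(tert-butyldimethylsilyl)oxy]ethyl]-3-ethyl-6-methyl-6-[[(triethylsilyl)oxy]methyl]oxan-2-one, via lithium enolate 12 (not isolated)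
Conditions: LiN(iPr)2, THF, −78 °C; EtI, DMPU, −78 → −30 °C
Reagents that add atoms: iodoethane, CCI
Why: Alkylation of a lactone enolate; the ethyl group should enter trans to the C7a arm, but either C7 epimer serves because the key step enolises this centre.

Step 10
Reactants: 13 (3R,4S,5S,6S)-4-(but-1-en-2-yl)-5-[2-[(tert-butyldimethylsilyl)oxy]ethyl]-3-ethyl-6-methyl-6-[[(triethylsilyl)oxy]methyl]oxan-2-one
Product: 14 (2S,3S,4S,5R)-4-(but-1-en-2-yl)-3-[2-[(tert-butyldimethylsilyl)oxy]ethyl]-5-ethyl-2-methyl-6-oxooxane-2-carbaldehyde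
Conditions: (COCl)2, DMSO, CH2Cl2, −78 → −30 °C; Et3N
Reagents that add atoms: none
Why: Swern oxidation applied directly to a primary triethylsilyl ether, which is cleaved and oxidised in one operation while the more robust tert-butyldimethylsilyl ether stays; the aldehyde has no α-hydrogen and cannot epimerise.

Step 11
Reactants: 14 (2S,3S,4S,5R)-4-(but-1-en-2-yl)-3-[2-[(tert-butyldimethylsilyl)oxy]ethyl]-5-ethyl-2-methyl-6-oxooxane-2-carbaldehyde
Product: 15 (3R,4S,5S,6S)-4-(but-1-en-2-yl)-5-[2-[(tert-butyldimethylsilyl)oxy]ethyl]-6-(2,2-dibromoethenyl)-3-ethyl-6-methyloxan-2-one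
Conditions: CBr4, PPh3, Et3N, CH2Cl2, 0 °C
Reagents that add atoms: carbon tetrabromide, BrC(Br)(Br)Br
Why: Ramirez dibromo-olefination (first stage of the Corey–Fuchs sequence); the buffered ylide tolerates the lactone, the silyl ether and the butenyl group.

Step 12
Reactants: 15 (3R,4S,5S,6S)-4-(but-1-en-2-yl)-5-[2-[(tert-butyldimethylsilyl)oxy]ethyl]-6-(2,2-dibromoethenyl)-3-ethyl-6-methyloxan-2-one
Product: 16 (3R,4S,5S,6S)-6-[(1Z,3E)-2-bromo-4-phenylbuta-1,3-dien-1-yl]-4-(but-1-en-2-yl)-5-[2-[(tert-butyldimethylsilyl)oxy]ethyl]-3-ethyl-6-methyloxan-2-one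
Conditions: (E)-PhCH=CHB(OH)2, Pd(PPh3)4 (cat.), TlOEt, THF/H2O, rt
Reagents that add atoms: (E)-(2-phenylethenyl)boronic acid, OB(O)/C=C/c1ccccc1
Why: Suzuki coupling of a 1,1-dibromoalkene; oxidative addition is selective for the bromide trans to the quaternary C4, so the styryl group is placed trans to C4 with retention of its own (E) geometry.

Step 13
Reactants: 16 (3R,4S,5S,6S)-6-[(1Z,3E)-2-bromo-4-phenylbuta-1,3-dien-1-yl]-4-(but-1-en-2-yl)-5-[2-[(tert-butyldimethylsilyl)oxy]ethyl]-3-ethyl-6-methyloxan-2-one
Product: 17 (3R,4S,5S,6S)-4-(but-1-en-2-yl)-5-[2-[(tert-butyldimethylsilyl)oxy]ethyl]-3-ethyl-6-[(1E,3E)-2-ethyl-4-phenylbuta-1,3-dien-1-yl]-6-methyloxan-2-one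
Conditions: Et2Zn, Pd(P(t-Bu)3)2 (cat.), THF, 0 °C → rt
Reagents that add atoms: diethylzinc, CC[Zn]CC
Why: Negishi coupling of the remaining alkenyl bromide with retention; the bulky trialkylphosphine is used because it suppresses isomerisation of 2-bromo-1,3-dienes, so the ethyl group ends cis to C4.

Step 14
Reactants: 17 (3R,4S,5S,6S)-4-(but-1-en-2-yl)-5-[2-[(tert-butyldimethylsilyl)oxy]ethyl]-3-ethyl-6-[(1E,3E)-2-ethyl-4-phenylbuta-1,3-dien-1-yl]-6-methyloxan-2-one
Product: 20 (1R,2S,5S,6R)-6-(but-1-en-2-yl)-5-[2-[(tert-butyldimethylsilyl)oxy]ethyl]-1,2-diethyl-4-methyl-2-[(E)-2-phenylethenyl]cyclohex-3-ene-1-carboxylic acid, via trimethylsilyl ketene acetal 18 (not isolated), via trimethylsilyl ester 19 (not isolated)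
Conditions: LiN(iPr)2, Me3SiCl/Et3N, THF, −78 °C → rt; PhMe, 80 °C; aq. citric acid
Reagents that add atoms: none
Why: LiN(iPr)2 removes the only α-hydrogen (on C7) and Me3SiCl present in the flask traps the enolate as cyclic ketene acetal 18, whose geometry is fixed by the ring. On warming, 18 undergoes a concerted [3,3] sigmatropic shift (Ireland–Claisen rearrangement) in which C6 bonds to C7 as the C4–O bond breaks, giving silyl ester 19 and, after mild acid, acid 20. The closest known reaction type is the Ireland–Claisen ring contraction of alkenyl-substituted lactones to cycloalkenecarboxylic acids (and of 6-alkenyl-1,4-dioxan-2-ones to dihydropyrans). Ring B closes through a six-centre pericyclic array, suprafacial on both three-atom components, that must be a boat because the two-atom C7a–C3a bridge spans C7 and C4 as in a bicyclo[2.2.2]octane. C7 is controlled by the C4 stereocentre, since the axial dienyl arm reaches only one face of the ketene acetal, which puts the carboxyl cis to H7a. C6 is controlled by the (E)-C5=C6 geometry within that boat, so the ethyl group cis to C4 ends trans to the carboxyl and cis to the C7 ethyl. The step needs one periselective pathway and clean enolisation; only the C5=C6 unit can reach C7, and no other α-hydrogen exists. The cost is a syn 1,3 contact between the C7a arm and the C6 ethyl group, which is why that arm is kept sp2 and small.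

Step 15
Reactants: 20 (1R,2S,5S,6R)-6-(but-1-en-2-yl)-5-[2-[(tert-butyldimethylsilyl)oxy]ethyl]-1,2-diethyl-4-methyl-2-[(E)-2-phenylethenyl]cyclohex-3-ene-1-carboxylic acid
Product: 21 methyl (1R,2S,5S,6R)-6-(but-1-en-2-yl)-5-[2-[(tert-butyldimethylsilyl)oxy]ethyl]-1,2-diethyl-4-methyl-2-[(E)-2-phenylethenyl]cyclohex-3-ene-1-carboxylate
Conditions: Me3SiCHN2, PhMe/MeOH, 0 °C
Reagents that add atoms: trimethylsilyldiazomethane, C[Si](C)(C)C=[N+]=[N-]
Why: Esterification by O-alkylation of the carboxylate, which is insensitive to hindrance at the acyl carbon; the ester stops lactonisation with the alcohol made in the next step.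

Step 16
Reactants: 21 methyl (1R,2S,5S,6R)-6-(but-1-en-2-yl)-5-[2-[(tert-butyldimethylsilyl)oxy]ethyl]-1,2-diethyl-4-methyl-2-[(E)-2-phenylethenyl]cyclohex-3-ene-1-carboxylate
Product: 23 methyl (1R,2S,5S,6R)-5-[2-[(tert-butyldimethylsilyl)oxy]ethyl]-1,2-diethyl-6-(1-hydroxybutan-2-yl)-4-methyl-2-[(E)-2-phenylethenyl]cyclohex-3-ene-1-carboxylate (side-chain epimers), via B-alkyl-9-borabicyclononane 22 (not isolated)
Conditions: 9-BBN, THF, 0 °C → rt; H2O2, aq. NaOAc
Reagents that add atoms: hydrogen peroxide, OO
Why: Hydroboration–oxidation; 9-BBN reacts with the terminal 1,1-disubstituted alkene far faster than with the trisubstituted ring alkene or the hindered styryl group, and the new centre C1 need not be controlled.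

Step 17
Reactants: 23 methyl (1R,2S,5S,6R)-5-[2-[(tert-butyldimethylsilyl)oxy]ethyl]-1,2-diethyl-6-(1-hydroxybutan-2-yl)-4-methyl-2-[(E)-2-phenylethenyl]cyclohex-3-ene-1-carboxylate (side-chain epimers)
Product: 24 methyl (1R,2S,5S,6R)-6-(1-carboxypropyl)-5-(carboxymethyl)-1,2-diethyl-4-methyl-2-[(E)-2-phenylethenyl]cyclohex-3-ene-1-carboxylate (side-chain epimers)
Conditions: CrO3, H2SO4, H2O, acetone, 0 °C → rt
Reagents that add atoms: chromium trioxide, O=[Cr](=O)=O; water, O
Why: Chromic acid oxidation of the primary alcohol to the acid; under the same acidic conditions the primary silyl ether is cleaved and oxidised, so both arms reach the acid level in one step.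

Step 18
Reactants: 24 methyl (1R,2S,5S,6R)-6-(1-carboxypropyl)-5-(carboxymethyl)-1,2-diethyl-4-methyl-2-[(E)-2-phenylethenyl]cyclohex-3-ene-1-carboxylate (side-chain epimers)
Product: 25 methyl (1R,2S,5S,6R)-1,2-diethyl-6-(1-methoxy-1-oxobutan-2-yl)-5-(2-methoxy-2-oxoethyl)-4-methyl-2-[(E)-2-phenylethenyl]cyclohex-3-ene-1-carboxylate (side-chain epimers)
Conditions: Me3SiCHN2, PhMe/MeOH, 0 °C
Reagents that add atoms: trimethylsilyldiazomethane, C[Si](C)(C)C=[N+]=[N-]
Why: Mild double esterification of the diacid without acid or base that could engage the ring alkene.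

Step 19
Reactants: 25 methyl (1R,2S,5S,6R)-1,2-diethyl-6-(1-methoxy-1-oxobutan-2-yl)-5-(2-methoxy-2-oxoethyl)-4-methyl-2-[(E)-2-phenylethenyl]cyclohex-3-ene-1-carboxylate (side-chain epimers)
Product: 27 dimethyl (3aS,6S,7R,7aR)-1,6,7-triethyl-3,4-dimethyl-2-oxo-6-[(E)-2-phenylethenyl]-2,3,3a,6,7,7a-hexahydro-1H-indene-3,7-dicarboxylate (C1 and C3 not controlled), via potassium enolate of the β-keto ester 26 (not isolated)
Conditions: KOtBu, THF, 0 °C → rt; MeI
Reagents that add atoms: iodomethane, CI
Why: Dieckmann condensation of a trans-1,2-disubstituted cyclohexene diester followed by C-methylation of the stabilised enolate in the same flask. Closure through the C3 enolate onto C2 gives the only enolisable β-keto ester, so reversible alternatives should funnel to it. The C7 ester, flanked by a quaternary and a tertiary carbon, is not expected to be attacked.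

Step 20
Reactants: 27 dimethyl (3aS,6S,7R,7aR)-1,6,7-triethyl-3,4-dimethyl-2-oxo-6-[(E)-2-phenylethenyl]-2,3,3a,6,7,7a-hexahydro-1H-indene-3,7-dicarboxylate (C1 and C3 not controlled)
Product: 29 (1S,3S,3aR,6S,7R,7aR)-1,6,7-triethyl-3,4-dimethyl-2-oxo-6-[(E)-2-phenylethenyl]-2,3,3a,6,7,7a-hexahydro-1H-indene-7-carboxylic acid, via lithium keto carboxylate epimer mixture 28 (not isolated)
Conditions: LiI, 2,4,6-collidine, reflux; NaOMe, MeOH, rt; 0.5 M HCl, 0 °C
Reagents that add atoms: none
Why: Iodide attacks both ester methyl groups (Krapcho-type dealkoxycarbonylation of the β-keto ester and SN2 cleavage of the hindered C7 ester, which avoids attack at the shielded acyl carbon). Methoxide then equilibrates C1 and C3 through the ketone enolate to the isomer with each substituent trans to its ring-fusion neighbour, which should be 29.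

## Compound list

1 | 3-[(tert-butyldimethylsilyl)oxy]propanal | O=CCCO[Si](C)(C)C(C)(C)C | starting material
2 | ethyl 2-[bis(2,2,2-trifluoroethoxy)phosphoryl]propanoate | CCOC(=O)C(C)P(=O)(OCC(F)(F)F)OCC(F)(F)F | starting material
3 | ethyl (2Z)-5-[(tert-butyldimethylsilyl)oxy]-2-methylpent-2-enoate | CCOC(=O)/C(C)=C\CCO[Si](C)(C)C(C)(C)C | intermediate
4 | (2Z)-5-[(tert-butyldimethylsilyl)oxy]-2-methylpent-2-en-1-ol | OC/C(C)=C\CCO[Si](C)(C)C(C)(C)C | intermediate
5 | [(2R,3S)-3-[2-[(tert-butyldimethylsilyl)oxy]ethyl]-2-methyloxiran-2-yl]methanol | OC[C@@]1(C)O[C@H]1CCO[Si](C)(C)C(C)(C)C | intermediate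
6 | (2S,3S)-3-[2-[(tert-butyldimethylsilyl)oxy]ethyl]-2-methylpent-4-ene-1,2-diol | OC[C@@](C)(O)[C@H](C=C)CCO[Si](C)(C)C(C)(C)C | intermediate
7 | (2S,3S)-3-[2-[(tert-butyldimethylsilyl)oxy]ethyl]-2-methyl-1-[(triethylsilyl)oxy]pent-4-en-2-ol | CC[Si](CC)(CC)OC[C@@](C)(O)[C@H](C=C)CCO[Si](C)(C)C(C)(C)C | intermediate
8 | (2S,3S)-3-[2-[(tert-butyldimethylsilyl)oxy]ethyl]-2-methyl-1-[(triethylsilyl)oxy]pent-4-en-2-yl prop-2-enoate | C=CC(=O)O[C@](C)(CO[Si](CC)(CC)CC)[C@H](C=C)CCO[Si](C)(C)C(C)(C)C | intermediate
9 | (5S,6S)-5-[2-[(tert-butyldimethylsilyl)oxy]ethyl]-6-methyl-6-[[(triethylsilyl)oxy]methyl]-5,6-dihydro-2H-pyran-2-one | O=C1C=C[C@H](CCO[Si](C)(C)C(C)(C)C)[C@@](C)(CO[Si](CC)(CC)CC)O1 | intermediate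
10 | trimethylsilyl ketene acetal of lactone 11 (2-trimethylsilyloxy-4H-pyran form) | C[Si](C)(C)OC1=C[C@@H](C(=C)CC)[C@H](CCO[Si](C)(C)C(C)(C)C)[C@@](C)(CO[Si](CC)(CC)CC)O1 | intermediate
11 | (4R,5S,6S)-4-(but-1-en-2-yl)-5-[2-[(tert-butyldimethylsilyl)oxy]ethyl]-6-methyl-6-[[(triethylsilyl)oxy]methyl]oxan-2-one | O=C1C[C@@H](C(=C)CC)[C@H](CCO[Si](C)(C)C(C)(C)C)[C@@](C)(CO[Si](CC)(CC)CC)O1 | intermediate
12 | lithium enolate of lactone 11 | [Li]OC1=C[C@@H](C(=C)CC)[C@H](CCO[Si](C)(C)C(C)(C)C)[C@@](C)(CO[Si](CC)(CC)CC)O1 | intermediate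
13 | (3R,4S,5S,6S)-4-(but-1-en-2-yl)-5-[2-[(tert-butyldimethylsilyl)oxy]ethyl]-3-ethyl-6-methyl-6-[[(triethylsilyl)oxy]methyl]oxan-2-one | C=C(CC)[C@H]1[C@H](CCO[Si](C)(C)C(C)(C)C)[C@@](C)(CO[Si](CC)(CC)CC)OC(=O)[C@@H]1CC | intermediate
14 | (2S,3S,4S,5R)-4-(but-1-en-2-yl)-3-[2-[(tert-butyldimethylsilyl)oxy]ethyl]-5-ethyl-2-methyl-6-oxooxane-2-carbaldehyde | C=C(CC)[C@H]1[C@H](CCO[Si](C)(C)C(C)(C)C)[C@@](C)(C=O)OC(=O)[C@@H]1CC | intermediate
15 | (3R,4S,5S,6S)-4-(but-1-en-2-yl)-5-[2-[(tert-butyldimethylsilyl)oxy]ethyl]-6-(2,2-dibromoethenyl)-3-ethyl-6-methyloxan-2-one | C=C(CC)[C@H]1[C@H](CCO[Si](C)(C)C(C)(C)C)[C@@](C)(C=C(Br)Br)OC(=O)[C@@H]1CC | intermediate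
16 | (3R,4S,5S,6S)-6-[(1Z,3E)-2-bromo-4-phenylbuta-1,3-dien-1-yl]-4-(but-1-en-2-yl)-5-[2-[(tert-butyldimethylsilyl)oxy]ethyl]-3-ethyl-6-methyloxan-2-one | C=C(CC)[C@H]1[C@H](CCO[Si](C)(C)C(C)(C)C)[C@@](C)(/C=C(Br)/C=C/c2ccccc2)OC(=O)[C@@H]1CC | intermediate
17 | (3R,4S,5S,6S)-4-(but-1-en-2-yl)-5-[2-[(tert-butyldimethylsilyl)oxy]ethyl]-3-ethyl-6-[(1E,3E)-2-ethyl-4-phenylbuta-1,3-dien-1-yl]-6-methyloxan-2-one | C=C(CC)[C@H]1[C@H](CCO[Si](C)(C)C(C)(C)C)[C@@](C)(/C=C(CC)/C=C/c2ccccc2)OC(=O)[C@@H]1CC | intermediate
18 | trimethylsilyl ketene acetal of lactone 17 | C=C(CC)[C@H]1[C@H](CCO[Si](C)(C)C(C)(C)C)[C@@](C)(/C=C(CC)/C=C/c2ccccc2)OC(O[Si](C)(C)C)=C1CC | intermediate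
19 | trimethylsilyl ester of acid 20 | C=C(CC)[C@H]1[C@H](CCO[Si](C)(C)C(C)(C)C)C(C)=C[C@@](/C=C/c2ccccc2)(CC)[C@]1(CC)C(=O)O[Si](C)(C)C | intermediate
20 | (1R,2S,5S,6R)-6-(but-1-en-2-yl)-5-[2-[(tert-butyldimethylsilyl)oxy]ethyl]-1,2-diethyl-4-methyl-2-[(E)-2-phenylethenyl]cyclohex-3-ene-1-carboxylic acid | C=C(CC)[C@H]1[C@H](CCO[Si](C)(C)C(C)(C)C)C(C)=C[C@@](/C=C/c2ccccc2)(CC)[C@]1(CC)C(=O)O | intermediate
21 | methyl (1R,2S,5S,6R)-6-(but-1-en-2-yl)-5-[2-[(tert-butyldimethylsilyl)oxy]ethyl]-1,2-diethyl-4-methyl-2-[(E)-2-phenylethenyl]cyclohex-3-ene-1-carboxylate | C=C(CC)[C@H]1[C@H](CCO[Si](C)(C)C(C)(C)C)C(C)=C[C@@](/C=C/c2ccccc2)(CC)[C@]1(CC)C(=O)OC | intermediate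
22 | B-alkyl-9-borabicyclo[3.3.1]nonane formed from 21 at the terminal carbon of the butenyl group | CCC(CB1C2CCCC1CCC2)[C@H]1[C@H](CCO[Si](C)(C)C(C)(C)C)C(C)=C[C@@](/C=C/c2ccccc2)(CC)[C@]1(CC)C(=O)OC | intermediate
23 | methyl (1R,2S,5S,6R)-5-[2-[(tert-butyldimethylsilyl)oxy]ethyl]-1,2-diethyl-6-(1-hydroxybutan-2-yl)-4-methyl-2-[(E)-2-phenylethenyl]cyclohex-3-ene-1-carboxylate, side-chain epimers | CCC(CO)[C@H]1[C@H](CCO[Si](C)(C)C(C)(C)C)C(C)=C[C@@](/C=C/c2ccccc2)(CC)[C@]1(CC)C(=O)OC | intermediate
24 | methyl (1R,2S,5S,6R)-6-(1-carboxypropyl)-5-(carboxymethyl)-1,2-diethyl-4-methyl-2-[(E)-2-phenylethenyl]cyclohex-3-ene-1-carboxylate, side-chain epimers | CCC(C(=O)O)[C@H]1[C@H](CC(=O)O)C(C)=C[C@@](/C=C/c2ccccc2)(CC)[C@]1(CC)C(=O)OC | intermediate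
25 | methyl (1R,2S,5S,6R)-1,2-diethyl-6-(1-methoxy-1-oxobutan-2-yl)-5-(2-methoxy-2-oxoethyl)-4-methyl-2-[(E)-2-phenylethenyl]cyclohex-3-ene-1-carboxylate, side-chain epimers | CCC(C(=O)OC)[C@H]1[C@H](CC(=O)OC)C(C)=C[C@@](/C=C/c2ccccc2)(CC)[C@]1(CC)C(=O)OC | intermediate
26 | potassium enolate of dimethyl 1,6,7-triethyl-4-methyl-2-oxo-6-[(E)-2-phenylethenyl]-2,3,3a,6,7,7a-hexahydro-1H-indene-3,7-dicarboxylate (C3a, C6, C7, C7a configured as in 29) | CCC1C(O[K])=C(C(=O)OC)[C@@H]2C(C)=C[C@@](/C=C/c3ccccc3)(CC)[C@](CC)(C(=O)OC)[C@H]21 | intermediate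
27 | dimethyl (3aS,6S,7R,7aR)-1,6,7-triethyl-3,4-dimethyl-2-oxo-6-[(E)-2-phenylethenyl]-2,3,3a,6,7,7a-hexahydro-1H-indene-3,7-dicarboxylate, C1 and C3 not controlled | CCC1C(=O)C(C)(C(=O)OC)[C@@H]2C(C)=C[C@@](/C=C/c3ccccc3)(CC)[C@](CC)(C(=O)OC)[C@H]21 | intermediate
28 | lithium (3aR,6S,7R,7aR)-1,6,7-triethyl-3,4-dimethyl-2-oxo-6-[(E)-2-phenylethenyl]-2,3,3a,6,7,7a-hexahydro-1H-indene-7-carboxylate, mixture of C1 and C3 epimers | CCC1C(=O)C(C)[C@@H]2C(C)=C[C@@](/C=C/c3ccccc3)(CC)[C@](CC)(C(=O)O[Li])[C@H]21 | intermediate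
29 | (1S,3S,3aR,6S,7R,7aR)-1,6,7-triethyl-3,4-dimethyl-2-oxo-6-[(E)-2-phenylethenyl]-2,3,3a,6,7,7a-hexahydro-1H-indene-7-carboxylic acid | CC[C@@H]1C(=O)[C@@H](C)[C@@H]2C(C)=C[C@@](/C=C/c3ccccc3)(CC)[C@](CC)(C(=O)O)[C@H]21 | target

## Step count and least certain steps

Total: 20 steps. Longest linear sequence: 20 steps, from **1** to **29**.

**Step 14 (key step).** The boat forces the C7a butenyl arm against the C6 ethyl group, so the rearrangement may be slow. The ketene acetal could then be lost by ionisation of the tertiary dienylic C4–O bond (fragmentation to a triene acid) or by hydrolysis back to the lactone. Fallback: from **17**, the enolate made with LiN(SiMe3)2 is brominated with N-bromosuccinimide to give (4R,5S,6S)-3-bromo-4-(but-1-en-2-yl)-5-[2-[(tert-butyldimethylsilyl)oxy]ethyl]-3-ethyl-6-[(1E,3E)-2-ethyl-4-phenylbuta-1,3-dien-1-yl]-6-methyloxan-2-one F1. Zinc dust and Me3SiCl in THF then generate the zinc enolate and ketene acetal **18** without amide base or amine salts (Reformatsky–Claisen rearrangement), and the route is rejoined at **20**.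

**Step 13.** Oxidative addition at the bromide cis to the quaternary C4 may be slow. Zerovalent palladium could then ionise the tertiary dienylic C4–O bond of the lactone, or the alkenylpalladium could isomerise or be reduced by β-hydride transfer from the ethyl group. Fallback: an olefination in place of the two couplings. Commercial diethyl cinnamylphosphonate is ethylated at its α-carbon (n-BuLi, EtI) to diethyl [(1E)-1-phenylpent-1-en-3-yl]phosphonate F2. Its lithium anion is condensed with aldehyde **14** (Horner–Wadsworth–Emmons reaction), which should favour the diene with the conjugating styryl group trans to C4. After separation of the minor isomer the route is rejoined at **17**.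

**Step 6.** Acylation of the hindered tertiary hydroxyl may stall, the triethylsilyl group may migrate from the primary to the tertiary oxygen under base, and the acrylate may polymerise. Fallback: from **7**, ozonolysis of the vinyl group (O3, CH2Cl2, −78 °C; PPh3) gives (2R,3S)-2-[2-[(tert-butyldimethylsilyl)oxy]ethyl]-3-hydroxy-3-methyl-4-[(triethylsilyl)oxy]butanal F3. Z-selective olefination with methyl bis(2,2,2-trifluoroethyl)phosphonoacetate and KN(SiMe3)2/18-crown-6 gives methyl (2Z,4S,5S)-4-[2-[(tert-butyldimethylsilyl)oxy]ethyl]-5-hydroxy-5-methyl-6-[(triethylsilyl)oxy]hex-2-enoate F4. This lactonises with catalytic DBU, and the route is rejoined at **9**.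

**Step 10.** The silyl ether to be oxidised is neopentyl, so cleavage by the chlorosulfonium salt may be slow, and the primary tert-butyldimethylsilyl ether may begin to compete. Fallback: from **13**, HF·pyridine buffered with pyridine (THF, 0 °C) removes only the triethylsilyl group to give (3R,4S,5S,6S)-4-(but-1-en-2-yl)-5-[2-[(tert-butyldimethylsilyl)oxy]ethyl]-3-ethyl-6-(hydroxymethyl)-6-methyloxan-2-one F5. Dess–Martin periodinane with NaHCO3 then gives **14**.

**Step 19.** In the ring B conformer with both arms axial, the C3 ester enolate lies next to the C7 ester and could close the wrong way to a bridged β-keto ester; retro-Claisen opening is the other hazard. Fallback: the C7 carboxyl is carried as a carboxylate, which cannot be acylated. From **20**, excess 9-BBN then H2O2/NaOAc gives (1R,2S,5S,6R)-5-[2-[(tert-butyldimethylsilyl)oxy]ethyl]-1,2-diethyl-6-(1-hydroxybutan-2-yl)-4-methyl-2-[(E)-2-phenylethenyl]cyclohex-3-ene-1-carboxylic acid F6. CrO3/H2SO4 gives (1R,2S,5S,6R)-6-(1-carboxypropyl)-5-(carboxymethyl)-1,2-diethyl-4-methyl-2-[(E)-2-phenylethenyl]cyclohex-3-ene-1-carboxylic acid F7. Methanol with catalytic H2SO4 at room temperature esterifies only the two unhindered acids, giving (1R,2S,5S,6R)-1,2-diethyl-6-(1-methoxy-1-oxobutan-2-yl)-5-(2-methoxy-2-oxoethyl)-4-methyl-2-[(E)-2-phenylethenyl]cyclohex-3-ene-1-carboxylic acid F8. Excess KOtBu followed by excess MeI effects the Dieckmann closure, the C3 methylation and the O-methylation of the carboxylate, and the route is rejoined at **27**.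

**Step 20.** Demethylation of the C7 ester may lag far behind the dealkoxycarbonylation, because its carboxylate is the poorer leaving group. Prolonged heating would then risk lactonisation onto C4=C5 or erosion of the styryl geometry. Fallback: the two tasks are separated and the ester is cleaved at the acyl carbon by a different mechanism. From **27**, LiCl in wet DMSO at 150 °C gives methyl (3aR,6S,7R,7aR)-1,6,7-triethyl-3,4-dimethyl-2-oxo-6-[(E)-2-phenylethenyl]-2,3,3a,6,7,7a-hexahydro-1H-indene-7-carboxylate F9 as an epimer mixture. KOtBu/H2O (2:1) in THF ("anhydrous hydroxide") then hydrolyses the hindered ester and equilibrates C1 and C3, and mild acidification gives **29**.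

## Further compounds

F1 | step 14 | (4R,5S,6S)-3-bromo-4-(but-1-en-2-yl)-5-[2-[(tert-butyldimethylsilyl)oxy]ethyl]-3-ethyl-6-[(1E,3E)-2-ethyl-4-phenylbuta-1,3-dien-1-yl]-6-methyloxan-2-one | C=C(CC)[C@H]1[C@H](CCO[Si](C)(C)C(C)(C)C)[C@@](C)(/C=C(CC)/C=C/c2ccccc2)OC(=O)C1(Br)CC
F2 | step 13 | diethyl [(1E)-1-phenylpent-1-en-3-yl]phosphonate | CCOP(=O)(OCC)C(CC)/C=C/c1ccccc1
F3 | step 6 | (2R,3S)-2-[2-[(tert-butyldimethylsilyl)oxy]ethyl]-3-hydroxy-3-methyl-4-[(triethylsilyl)oxy]butanal | O=C[C@H](CCO[Si](C)(C)C(C)(C)C)[C@](C)(O)CO[Si](CC)(CC)CC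
F4 | step 6 | methyl (2Z,4S,5S)-4-[2-[(tert-butyldimethylsilyl)oxy]ethyl]-5-hydroxy-5-methyl-6-[(triethylsilyl)oxy]hex-2-enoate | COC(=O)/C=C\[C@H](CCO[Si](C)(C)C(C)(C)C)[C@](C)(O)CO[Si](CC)(CC)CC
F5 | step 10 | (3R,4S,5S,6S)-4-(but-1-en-2-yl)-5-[2-[(tert-butyldimethylsilyl)oxy]ethyl]-3-ethyl-6-(hydroxymethyl)-6-methyloxan-2-one | C=C(CC)[C@H]1[C@H](CCO[Si](C)(C)C(C)(C)C)[C@@](C)(CO)OC(=O)[C@@H]1CC
F6 | step 19 | (1R,2S,5S,6R)-5-[2-[(tert-butyldimethylsilyl)oxy]ethyl]-1,2-diethyl-6-(1-hydroxybutan-2-yl)-4-methyl-2-[(E)-2-phenylethenyl]cyclohex-3-ene-1-carboxylic acid, side-chain epimers | CCC(CO)[C@H]1[C@H](CCO[Si](C)(C)C(C)(C)C)C(C)=C[C@@](/C=C/c2ccccc2)(CC)[C@]1(CC)C(=O)O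
F7 | step 19 | (1R,2S,5S,6R)-6-(1-carboxypropyl)-5-(carboxymethyl)-1,2-diethyl-4-methyl-2-[(E)-2-phenylethenyl]cyclohex-3-ene-1-carboxylic acid, side-chain epimers | CCC(C(=O)O)[C@H]1[C@H](CC(=O)O)C(C)=C[C@@](/C=C/c2ccccc2)(CC)[C@]1(CC)C(=O)O
F8 | step 19 | (1R,2S,5S,6R)-1,2-diethyl-6-(1-methoxy-1-oxobutan-2-yl)-5-(2-methoxy-2-oxoethyl)-4-methyl-2-[(E)-2-phenylethenyl]cyclohex-3-ene-1-carboxylic acid, side-chain epimers | CCC(C(=O)OC)[C@H]1[C@H](CC(=O)OC)C(C)=C[C@@](/C=C/c2ccccc2)(CC)[C@]1(CC)C(=O)O
F9 | step 20 | methyl (3aR,6S,7R,7aR)-1,6,7-triethyl-3,4-dimethyl-2-oxo-6-[(E)-2-phenylethenyl]-2,3,3a,6,7,7a-hexahydro-1H-indene-7-carboxylate, C1 and C3 epimers | CCC1C(=O)C(C)[C@@H]2C(C)=C[C@@](/C=C/c3ccccc3)(CC)[C@](CC)(C(=O)OC)[C@H]21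
A1 | alternative 1 | (3E,6E)-1,8-bis(benzyloxy)-4-ethyl-6-methylnona-3,6-dien-5-one, C8 configured as drawn | CC/C(=C\CCOCc1ccccc1)C(=O)/C(C)=C/[C@H](C)OCc1ccccc1
A2 | alternative 1 | all-trans 3-[2-(benzyloxy)ethyl]-4-[1-(benzyloxy)ethyl]-2-ethyl-5-methylcyclopentan-1-one, configured as drawn | CC[C@@H]1C(=O)[C@@H](C)[C@H]([C@H](C)OCc2ccccc2)[C@H]1CCOCc1ccccc1
A3 | alternative 2 | methyl 3-ethenyl-2,3-diethyl-2-[2-ethyl-4-methyl-3-oxo-5-(prop-1-en-2-yl)cyclopentyl]pent-4-enoate, configured as drawn | CC[C@@H]1C(=O)[C@@H](C)[C@H](C(C)=C)[C@H]1[C@@](CC)(C(=O)OC)C(CC)(C=C)C=C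
A4 | alternative 2 | methyl 6-ethenyl-1,6,7-triethyl-3,4-dimethyl-2-oxo-2,3,3a,6,7,7a-hexahydro-1H-indene-7-carboxylate, configured as drawn | CC[C@@H]1C(=O)[C@@H](C)[C@@H]2C(C)=C[C@@](C=C)(CC)[C@](CC)(C(=O)OC)[C@H]21
A5 | alternative 3 | 2,3-diethylmaleic anhydride (3,4-diethylfuran-2,5-dione) | CCC1=C(CC)C(=O)OC1=O
A6 | alternative 3 | (2R,5R)-1-[(1E)-3-[(tert-butyldimethylsilyl)oxy]buta-1,3-dien-1-yl]-2,5-diphenylpyrrolidine, drawn as one antipode; the antipode that delivers A7 would be used | C=C(O[Si](C)(C)C(C)(C)C)/C=C/N1[C@@H](c2ccccc2)CC[C@@H]1c1ccccc1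
A7 | alternative 3 | cis-3a,7a-diethyl-7,7a-dihydro-2-benzofuran-1,3,6(3aH)-trione, enantiomer as drawn | O=C1C=C[C@@]2(CC)C(=O)OC(=O)[C@@]2(CC)C1
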